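**Plan**

1. Retrosynthesis: C2–CH2Br and C3–CH2OH go back to a lactone carbonyl at C2 and a bare C3. The C5a–C6 and C7–Br bonds are then cut together, leaving a monocyclic oxepin-2-one. This is cut at C5=C5a and at the ester C–O bond into (S)-linalool and a (3S)-3-silylhex-4-enoic acid.
2. Forward: ester, then the seven-membered lactone (ring-closing metathesis), then the bromocyclohexane (bromonium cyclisation, the last ring), then the C3 side chain, then the C2 side chain.
3. The event rests on C9a, which carries both the ring oxygen and the 4-methylpent-3-enyl chain. The chain alkene (future C6=C7) lies 1,5 to C5a, and C5a is the γ-carbon of an allylsilane whose silicon sits on C4 of the oxepinone.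
4. Stereochemistry: C9a comes from Sharpless epoxidation of geraniol. The C–Si centre is bought and is passed on to C5a (anti-SE2′) in the key step, which also sets C7 (chair, anti addition). C2 is set last, by hydroboration anti to the C9a methyl group.
5. Helpers: the silyl group (lost in the key step), the lactone carbonyl (keeps O1 non-nucleophilic, later becomes C2) and a PMB ether.

Key step: step 7

Assumption: locants in the running text are those of the target's 1-benzoxepine skeleton unless a numbered compound is named, and crotylsilane ester 5 is taken as a catalogue reagent.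

**Step 1**
Reactants: 1 geraniol
Product: 2 [(2S,3S)-3-methyl-3-(4-methylpent-3-en-1-yl)oxiran-2-yl]methanol
Conditions: Ti(OiPr)4 (cat.), L-(+)-DET (cat.), t-BuOOH, 4 Å MS, CH2Cl2, −20 °C
Reagents that add atoms: tert-butyl hydroperoxide, CC(C)(C)OO
Why: Sharpless asymmetric epoxidation of the allylic alcohol; the L-(+)-tartrate complex delivers oxygen to the face that gives the (2S,3S)-epoxide and so fixes the future C9a.

**Step 2**
Reactants: 2 [(2S,3S)-3-methyl-3-(4-methylpent-3-en-1-yl)oxiran-2-yl]methanol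
Product: 3 (2S,3R)-3-(iodomethyl)-2-methyl-2-(4-methylpent-3-en-1-yl)oxirane
Conditions: I2, PPh3, imidazole, CH2Cl2, 0 °C
Reagents that add atoms: iodine, II
Why: Appel-type iodination of the primary alcohol under neutral conditions should leave the epoxide and both stereocentres untouched.

**Step 3**
Reactants: 3 (2S,3R)-3-(iodomethyl)-2-methyl-2-(4-methylpent-3-en-1-yl)oxirane
Product: 4 (3S)-3,7-dimethylocta-1,6-dien-3-ol [(S)-linalool]
Conditions: Zn dust, AcOH, EtOH, 0 °C → rt
Reagents that add atoms: none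
Why: Zinc insertion into the C–I bond and β-elimination opens the epoxide (reductive elimination of a 2,3-epoxy iodide) to the tertiary allylic alcohol; the C–O bond at the carbinol carbon is not broken, so its configuration is retained.

**Step 4**
Reactants: 5 methyl (3S,4E)-3-[dimethyl(phenyl)silyl]hex-4-enoate
Product: 6 (3S,4E)-3-[dimethyl(phenyl)silyl]hex-4-enoic acid
Conditions: LiOH, THF/H2O, rt; then 1 M HCl
Reagents that add atoms: lithium hydroxide, [Li+].[OH-]
Why: Plain ester saponification; the β-silyl stereocentre is not enolisable under these conditions and should stay intact.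

**Step 5**
Reactants: 4 (S)-linalool; 6 (3S,4E)-3-[dimethyl(phenyl)silyl]hex-4-enoic acid
Product: 7 (3S)-3,7-dimethylocta-1,6-dien-3-yl (3S,4E)-3-[dimethyl(phenyl)silyl]hex-4-enoate
Conditions: DCC, DMAP, CH2Cl2, 0 °C → rt
Reagents that add atoms: none
Why: Steglich esterification, the standard neutral acylation of tertiary alcohols, avoids acid that would ionise the tertiary allylic system; no stereocentre is touched.

**Step 6**
Reactants: 7 (3S)-3,7-dimethylocta-1,6-dien-3-yl (3S,4E)-3-[dimethyl(phenyl)silyl]hex-4-enoate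
Product: 8 (4S,7S)-4-[dimethyl(phenyl)silyl]-7-methyl-7-(4-methylpent-3-en-1-yl)-4,7-dihydrooxepin-2(3H)-one
Conditions: Hoveyda–Grubbs II (5 mol %), toluene (2 mM), 80 °C
Reagents that add atoms: none
Why: Ring-closing metathesis between the vinyl and propenyl groups closes the seven-membered lactone with loss of propene; the ring forces the cis alkene, and the ester form of the tertiary alcohol should slow the competing closure onto the trisubstituted alkene.

**Step 7**
Reactants: 8 (4S,7S)-4-[dimethyl(phenyl)silyl]-7-methyl-7-(4-methylpent-3-en-1-yl)-4,7-dihydrooxepin-2(3H)-one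
Product: 9 (5aS,7S,9aS)-7-bromo-6,6,9a-trimethyl-5a,6,7,8,9,9a-hexahydro-1-benzoxepin-2(3H)-one
Conditions: TBCO (1.1 equiv), MeNO2, 0 °C, dark; aq. NaHCO3 work-up
Reagents that add atoms: 2,4,4,6-tetrabromocyclohexa-2,5-dien-1-one (TBCO), O=C1C(Br)=CC(Br)(Br)C=C1Br
Why: Proposed new method: TBCO should transfer Br+ reversibly to the most electron-rich π-bond, the trisubstituted side-chain alkene, and the bromonium ion is opened at its tertiary carbon by C6 of 8 (the γ-carbon of the cyclic allylsilane), after which the β-silyl cation at C5 gives PhMe2Si+ to the tribromophenoxide and leaves the C4=C5 alkene; the closest known reactions are bromonium-induced polyene cyclisation and allylsilane-terminated cation–olefin cyclisation, which have not been merged on a cyclic allylsilane. The cyclohexane closes through a chair, 6-endo with respect to the bromonium ion (both of its carbons end in the ring) and exo with respect to the ring alkene. C7 of 9 is set by anti addition across the side-chain alkene within this chair, which puts bromine equatorial and trans to the new C5a–C6 bond. C5a of 9 is set by the anti-SE2′ rule: the electrophile must enter anti to the pseudoaxial C4–Si bond, and with the (4S)-silane this is the face syn to the C7 methyl group of 8, so the new bond ends antiperiplanar to the ring C–O bond and the ring fusion is trans, against the cis preference that an unactivated ring alkene would show. The step needs Br+ to choose the side-chain alkene over the allylsilane; the allylic acyloxy group and the β-carbonyl make the ring alkene the poorer donor, and only the tethered opening is productive. The ring oxygen is acylated (lactone), which should keep it from capturing the bromonium ion as an oxonium ion.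

**Step 8**
Reactants: 9 (5aS,7S,9aS)-7-bromo-6,6,9a-trimethyl-5a,6,7,8,9,9a-hexahydro-1-benzoxepin-2(3H)-one
Product: 11 (5aS,7S,9aS)-7-bromo-3-{[(4-methoxybenzyl)oxy]methyl}-6,6,9a-trimethyl-5a,6,7,8,9,9a-hexahydro-1-benzoxepin-2(5H)-one, via β,γ-unsaturated alkylation product 10 (not isolated)
Conditions: LDA, THF, −78 °C; PMBOCH2Cl, −78 → −20 °C; then DBU, rt
Reagents that add atoms: 4-methoxybenzyl chloromethyl ether, COc1ccc(COCCl)cc1
Why: The lactone dienolate should alkylate at its α-carbon with the α-chloro ether (enolate alkoxymethylation), and DBU then moves the alkene into conjugation (β,γ → α,β isomerisation), which makes C3 trigonal so that no stereocentre of the product is created; the equatorial bromide has no anti-periplanar hydrogen for E2.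

**Step 9**
Reactants: 11 (5aS,7S,9aS)-7-bromo-3-{[(4-methoxybenzyl)oxy]methyl}-6,6,9a-trimethyl-5a,6,7,8,9,9a-hexahydro-1-benzoxepin-2(5H)-one
Product: 12 (5aS,7S,9aS)-7-bromo-3-{[(4-methoxybenzyl)oxy]methyl}-6,6,9a-trimethyl-2-methylidene-2,5,5a,6,7,8,9,9a-octahydro-1-benzoxepine
Conditions: Cp2TiMe2, toluene, 70 °C, dark
Reagents that add atoms: dimethyltitanocene, C[Ti](C)(C1C=CC=C1)C1C=CC=C1
Why: Petasis methylenation converts the lactone carbonyl into the exocyclic enol ether without acid or base, so the alkyl bromide, the PMB ether and all stereocentres should survive.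

**Step 10**
Reactants: 12 (5aS,7S,9aS)-7-bromo-3-{[(4-methoxybenzyl)oxy]methyl}-6,6,9a-trimethyl-2-methylidene-2,5,5a,6,7,8,9,9a-octahydro-1-benzoxepine
Product: 14 [(2R,5aS,7S,9aS)-7-bromo-3-{[(4-methoxybenzyl)oxy]methyl}-6,6,9a-trimethyl-2,5,5a,6,7,8,9,9a-octahydro-1-benzoxepin-2-yl]methanol, via B-alkyl-9-BBN adduct 13 (not isolated)
Conditions: 9-BBN, THF, 0 °C → rt; then H2O2, aq. NaOH, 0 °C
Reagents that add atoms: 9-borabicyclo[3.3.1]nonane, B1C2CCCC1CCC2 (boron and its ring in 13 only); hydrogen peroxide, OO (oxygen of 14)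
Why: Hydroboration–oxidation of the exocyclic enol ether puts boron on the terminal carbon, and hydrogen should reach C2 from the face opposite the axial C9a methyl group (1,3 across O1), which gives the (2R) centre with CH2OH syn to that methyl group.

**Step 11**
Reactants: 14 [(2R,5aS,7S,9aS)-7-bromo-3-{[(4-methoxybenzyl)oxy]methyl}-6,6,9a-trimethyl-2,5,5a,6,7,8,9,9a-octahydro-1-benzoxepin-2-yl]methanol
Product: 15 (2R,5aS,7S,9aS)-7-bromo-2-(bromomethyl)-3-{[(4-methoxybenzyl)oxy]methyl}-6,6,9a-trimethyl-2,5,5a,6,7,8,9,9a-octahydro-1-benzoxepine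
Conditions: CBr4, PPh3, 2,6-lutidine, CH2Cl2, 0 °C
Reagents that add atoms: carbon tetrabromide, BrC(Br)(Br)Br
Why: Appel bromination of the primary alcohol proceeds by SN2 at the CH2 carbon and touches no stereocentre.

**Step 12**
Reactants: 15 (2R,5aS,7S,9aS)-7-bromo-2-(bromomethyl)-3-{[(4-methoxybenzyl)oxy]methyl}-6,6,9a-trimethyl-2,5,5a,6,7,8,9,9a-octahydro-1-benzoxepine
Product: 16 [(2R,5aS,7S,9aS)-7-bromo-2-(bromomethyl)-6,6,9a-trimethyl-2,5,5a,6,7,8,9,9a-octahydro-1-benzoxepin-3-yl]methanol
Conditions: DDQ, CH2Cl2/pH 7 buffer, 0 °C → rt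
Reagents that add atoms: none
Why: Oxidative cleavage of the PMB ether with DDQ is neutral and should leave both C–Br bonds, the trisubstituted alkene and the tertiary ether untouched.

**Compound list**

1 | geraniol [(2E)-3,7-dimethylocta-2,6-dien-1-ol] | CC(C)=CCC/C(C)=C/CO | starting material
2 | [(2S,3S)-3-methyl-3-(4-methylpent-3-en-1-yl)oxiran-2-yl]methanol | CC(C)=CCC[C@]1(C)O[C@H]1CO | intermediate
3 | (2S,3R)-3-(iodomethyl)-2-methyl-2-(4-methylpent-3-en-1-yl)oxirane | CC(C)=CCC[C@]1(C)O[C@H]1CI | intermediate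
4 | (3S)-3,7-dimethylocta-1,6-dien-3-ol | CC(C)=CCC[C@](C)(O)C=C | intermediate
5 | methyl (3S,4E)-3-[dimethyl(phenyl)silyl]hex-4-enoate | C/C=C/[C@H](CC(=O)OC)[Si](C)(C)c1ccccc1 | starting material
6 | (3S,4E)-3-[dimethyl(phenyl)silyl]hex-4-enoic acid | C/C=C/[C@H](CC(=O)O)[Si](C)(C)c1ccccc1 | intermediate
7 | (3S)-3,7-dimethylocta-1,6-dien-3-yl (3S,4E)-3-[dimethyl(phenyl)silyl]hex-4-enoate | C/C=C/[C@H](CC(=O)O[C@@](C)(CCC=C(C)C)C=C)[Si](C)(C)c1ccccc1 | intermediate
8 | (4S,7S)-4-[dimethyl(phenyl)silyl]-7-methyl-7-(4-methylpent-3-en-1-yl)-4,7-dihydrooxepin-2(3H)-one | O=C1C[C@@H](C=C[C@](C)(CCC=C(C)C)O1)[Si](C)(C)c1ccccc1 | intermediate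
9 | (5aS,7S,9aS)-7-bromo-6,6,9a-trimethyl-5a,6,7,8,9,9a-hexahydro-1-benzoxepin-2(3H)-one | CC1(C)[C@@H](Br)CC[C@]2(C)OC(=O)CC=C[C@@H]12 | intermediate
10 | (5aS,7S,9aS)-7-bromo-3-{[(4-methoxybenzyl)oxy]methyl}-6,6,9a-trimethyl-5a,6,7,8,9,9a-hexahydro-1-benzoxepin-2(3H)-one (both C3 epimers) | CC1(C)[C@@H](Br)CC[C@]2(C)OC(=O)C(COCc3ccc(OC)cc3)C=C[C@@H]12 | intermediate
11 | (5aS,7S,9aS)-7-bromo-3-{[(4-methoxybenzyl)oxy]methyl}-6,6,9a-trimethyl-5a,6,7,8,9,9a-hexahydro-1-benzoxepin-2(5H)-one | CC1(C)[C@@H](Br)CC[C@]2(C)OC(=O)C(COCc3ccc(OC)cc3)=CC[C@@H]12 | intermediate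
12 | (5aS,7S,9aS)-7-bromo-3-{[(4-methoxybenzyl)oxy]methyl}-6,6,9a-trimethyl-2-methylidene-2,5,5a,6,7,8,9,9a-octahydro-1-benzoxepine | CC1(C)[C@@H](Br)CC[C@]2(C)OC(=C)C(COCc3ccc(OC)cc3)=CC[C@@H]12 | intermediate
13 | 9-{[(5aS,7S,9aS)-7-bromo-3-{[(4-methoxybenzyl)oxy]methyl}-6,6,9a-trimethyl-2,5,5a,6,7,8,9,9a-octahydro-1-benzoxepin-2-yl]methyl}-9-borabicyclo[3.3.1]nonane (CH2B syn to the C9a methyl group) | CC1(C)[C@@H](Br)CC[C@]2(C)O[C@@H](CB3C4CCCC3CCC4)C(COCc5ccc(OC)cc5)=CC[C@@H]12 | intermediate
14 | [(2R,5aS,7S,9aS)-7-bromo-3-{[(4-methoxybenzyl)oxy]methyl}-6,6,9a-trimethyl-2,5,5a,6,7,8,9,9a-octahydro-1-benzoxepin-2-yl]methanol | CC1(C)[C@@H](Br)CC[C@]2(C)O[C@@H](CO)C(COCc3ccc(OC)cc3)=CC[C@@H]12 | intermediate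
15 | (2R,5aS,7S,9aS)-7-bromo-2-(bromomethyl)-3-{[(4-methoxybenzyl)oxy]methyl}-6,6,9a-trimethyl-2,5,5a,6,7,8,9,9a-octahydro-1-benzoxepine | CC1(C)[C@@H](Br)CC[C@]2(C)O[C@@H](CBr)C(COCc3ccc(OC)cc3)=CC[C@@H]12 | intermediate
16 | [(2R,5aS,7S,9aS)-7-bromo-2-(bromomethyl)-6,6,9a-trimethyl-2,5,5a,6,7,8,9,9a-octahydro-1-benzoxepin-3-yl]methanol | CC1(C)[C@@H](Br)CC[C@]2(C)O[C@@H](CBr)C(CO)=CC[C@@H]12 | target

**Step count**

Total step count: 12. Longest linear sequence: 11 steps (geraniol 1 to 16 through steps 1–3 and 5–12).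

**Steps most likely to fail**

Step 7 (proposed new method). The brominating agent may attack the allylsilane π-bond directly and remove silicon (bromodesilylation), or the bromonium ion may be lost by elimination before the strained anti-SE2′ closure can occur. Fallback with known chemistry, from 8 back to 9: Shi epoxidation of 8 (D-fructose-derived ketone, Oxone, buffered MeCN/DMM, 0 °C) is selective for the trisubstituted alkene and should give the (R)-configured side-chain epoxide, (4S,7S)-7-{2-[(2R)-3,3-dimethyloxiran-2-yl]ethyl}-4-[dimethyl(phenyl)silyl]-7-methyl-4,7-dihydrooxepin-2(3H)-one F1. Opening at the less hindered carbon with Li2NiBr4 in THF, with inversion, should give the bromohydrin (4S,7S)-7-[(3S)-3-bromo-4-hydroxy-4-methylpentyl]-4-[dimethyl(phenyl)silyl]-7-methyl-4,7-dihydrooxepin-2(3H)-one F2. Ionisation of its tertiary hydroxyl group (HFIP, catalytic TfOH, −20 °C), assisted by the neighbouring bromine, regenerates the same bromonium ion on one defined face with no free Br+ in the flask, and cyclisation onto the allylsilane should then give 9.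

Step 6. The ruthenium carbene may close onto the trisubstituted side-chain alkene instead (five-membered ring with loss of isobutene), and initiation at two hindered alkenes may be slow. Fallback, from 7 back to 8: the side-chain alkene is masked by selective epoxidation with mCPBA (CH2Cl2, NaHCO3, 0 °C) to give (3S)-5-(3,3-dimethyloxiran-2-yl)-3-methylpent-1-en-3-yl (3S,4E)-3-[dimethyl(phenyl)silyl]hex-4-enoate F3. Ring-closing metathesis under the conditions of step 6 then has only one pathway and gives (4S,7S)-7-[2-(3,3-dimethyloxiran-2-yl)ethyl]-4-[dimethyl(phenyl)silyl]-7-methyl-4,7-dihydrooxepin-2(3H)-one F4. Deoxygenation of the epoxide with Cp2TiCl (from Cp2TiCl2 and Zn, THF, rt) returns the alkene and 8.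

Step 10. Hydride delivery to C2 may occur with poor facial selectivity, or the β-alkoxy borane may eliminate before oxidation. Fallback, from 11 back to 15: (bromomethyl)lithium (CH2Br2, n-BuLi, THF, −78 °C) adds to the lactone carbonyl of 11 to give the lactol (5aS,7S,9aS)-7-bromo-2-(bromomethyl)-2-hydroxy-3-{[(4-methoxybenzyl)oxy]methyl}-6,6,9a-trimethyl-2,5,5a,6,7,8,9,9a-octahydro-1-benzoxepine F5. Ionic reduction (Et3SiH, BF3·OEt2, CH2Cl2, −78 °C) of the derived oxocarbenium ion should deliver hydride anti to the C9a methyl group and give 15 directly, bypassing steps 9–11.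

**Further compounds**

F1 | step 7 | (4S,7S)-7-{2-[(2R)-3,3-dimethyloxiran-2-yl]ethyl}-4-[dimethyl(phenyl)silyl]-7-methyl-4,7-dihydrooxepin-2(3H)-one | O=C1C[C@@H](C=C[C@](C)(CC[C@H]2OC2(C)C)O1)[Si](C)(C)c1ccccc1
F2 | step 7 | (4S,7S)-7-[(3S)-3-bromo-4-hydroxy-4-methylpentyl]-4-[dimethyl(phenyl)silyl]-7-methyl-4,7-dihydrooxepin-2(3H)-one | O=C1C[C@@H](C=C[C@](C)(CC[C@H](Br)C(C)(C)O)O1)[Si](C)(C)c1ccccc1
F3 | step 6 | (3S)-5-(3,3-dimethyloxiran-2-yl)-3-methylpent-1-en-3-yl (3S,4E)-3-[dimethyl(phenyl)silyl]hex-4-enoate (both epoxide epimers) | C/C=C/[C@H](CC(=O)O[C@@](C)(CCC1OC1(C)C)C=C)[Si](C)(C)c1ccccc1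
F4 | step 6 | (4S,7S)-7-[2-(3,3-dimethyloxiran-2-yl)ethyl]-4-[dimethyl(phenyl)silyl]-7-methyl-4,7-dihydrooxepin-2(3H)-one (both epoxide epimers) | O=C1C[C@@H](C=C[C@](C)(CCC2OC2(C)C)O1)[Si](C)(C)c1ccccc1
F5 | step 10 | (5aS,7S,9aS)-7-bromo-2-(bromomethyl)-2-hydroxy-3-{[(4-methoxybenzyl)oxy]methyl}-6,6,9a-trimethyl-2,5,5a,6,7,8,9,9a-octahydro-1-benzoxepine (both anomers) | CC1(C)[C@@H](Br)CC[C@]2(C)OC(O)(CBr)C(COCc3ccc(OC)cc3)=CC[C@@H]12
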